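## The problem

Compound 13 is a 1-aryl-1,2-dihydronaphthalene. A catechol ring A is fused to ring B, whose four non-aromatic carbons all differ: C1 carries the 4-hydroxyphenyl group, C2 and C3 one 2,4-dihydroxybenzoyl group each, and C4 is the vinylic CH of a C3=C4 bond conjugated with ring A and the C3 ketone. These dihydronaphthalene locants are used for all intermediates.

The two stereocentres are adjacent and trans, (1R,2S). C1 is doubly benzylic and fixed once made; C2 is α to a ketone and can epimerise. One centre must therefore be set absolutely and the other must follow from it. Here C2 is set first and directs the entry of the aryl group at C1.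

The free compound is fragile. Seven phenols (a catechol, two hydroxyls ortho to ketones) are sensitive to air and base. A 2'-hydroxyl can add to C4 of the enone, the 1,4-diketone across C2/C3 can close to a furan in acid, and the dihydronaphthalene aromatises on loss of H2. The phenols therefore stay masked to the end, and C3=C4 must be made without an oxidant.

The enabling feature is that ring B without C2 (C8a–C1–C3–C4–C4a plus ring A) is the skeleton of 5,6-dimethoxy-1-indanone, which already has the ring A oxygens and a carbonyl at C4. In the derived 2-aroylindenone the C1=C3 bond is doubly activated, so C2 with its aroyl group can be delivered to both ends as a one-carbon ylide unit. The resulting cyclopropane has the donor ring A on C1 and two acyl groups on C3; heterolysis of C1–C3 restores a six-membered ring B while an arene enters at C1.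

## Retrosynthesis

**13 ⇒ 12.** The seven O–methyl bonds are cut last. Methyl ethers are preferred to benzyl or acetal groups because 1, 2, 7 and 9 are all sold as methyl ethers and because they alone survive NaH, an amine/carbonate base, a strong Lewis acid in HFIP and a palladium reduction. The forward step must cleave even the two ethers para to the ketones without letting a freed 2'-hydroxyl add to C4.

**12 ⇒ 11 ⇒ 10.** The C4–H bond is traced to a C4–O bond: 12 from enol triflate 11, and 11 from enol 10, the tautomer of a C4 ketone. The oxygen on C4 is what links ring B to an indanone, and it is removed by substitution. A dehydrogenative route to C3=C4 would need an oxidant, and a reduction–dehydration would have to tell three aryl ketones apart. The forward steps must sulfonylate the ring oxygen, not the aroyl oxygen, and reduce C–O without touching C3=C4.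

**10 ⇒ 8 + 9.** The C1–aryl bond is cut and C1 is re-joined to C3, giving cyclopropane 8 and anisole 9. This cut removes a substituent and contracts ring B at once. C3 of 10, flanked by two carbonyls, is the ideal leaving carbon of a donor–acceptor opening, and C1, para to the C6 methoxy group, the ideal cationic carbon. In 8 the three stereocentres are locked in a bicycle and only C2 has to survive. The forward reaction must break the C1–C3 fusion bond and not C1–C2, must arylate C1 through the para position of 9 faster than the C2 proton is lost, and must do so trans to the C2 aroyl group.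

**8 ⇒ 6 + 7.** Cyclopropane 8 is cut at C1–C2 and C2–C3. This removes C2 with its aroyl group as the ylide carbon of bromoketone 7 and leaves indenone 6. The other two-bond cuts of the three-membered ring would need a carbene at C1 or C3 and a tethered alkene built over several steps. This cut uses a commercial bromide and a flat, doubly activated alkene whose faces a chiral ylide can distinguish; 6 has no stereocentre. The forward reaction must choose one face of 6, place the aroyl group exo, and close through carbon C3 rather than the aroyl oxygen.

**6 ⇒ 3 ⇒ 1 + 2.** Indenone 6 cannot be stored, so C1=C3 is introduced last by selenoxide elimination from diketone 3. The C3–acyl bond of 3 is cut to 1 and 2 (crossed Claisen condensation), both commercial and carrying all ring A and aroyl oxygens. The forward steps ask only that indanone self-condensation be suppressed and that 6 be used as soon as formed.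

## Roads not taken

**Alternative 1:** Ring A is cut. C4a–C8a, C5–C6 and C7–C8 would form in one cobalt-mediated [2+2+2] cyclotrimerisation (CpCo(CO)2, light) of 1,7-diyne A2 with diborylacetylene A3, giving bis(boronate) A1. A2 is the C1–C4 chain of ring B with both stereocentres, both aroyl groups and a terminal alkyne at each end. Oxidation of two C–B bonds and cleavage of five methyl ethers would follow.
- Merits: rings A and B close together; the catechol oxygens enter as boronates and are unmasked by mild oxidation; no carbocation is involved; ring A could be varied freely.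
- Weak points: the key step sets no stereocentre. A2 must already hold the (1R,2S) pair in an open chain where C1 is propargylic and benzylic and C2 is α to a ketone, so both are exposed to allene formation and enolisation. A2 is also a conjugated ynenone that can bind cobalt, and making it enantiopure would take more steps than the whole chosen route.
- Comparison: this road is better in ring A flexibility and in mildness toward the catechol. The chosen plan offers a commercial indanone that already is ring A, and a key step that creates the stereocentres instead of having to preserve them.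

**Alternative 2:** Ring B is cut at C1–C2 and C3–C4. Photoenolisation of 2-benzylbenzaldehyde A5 with Ti(OiPr)4 and a TADDOL ligand, and cycloaddition with the symmetric E-enedione A6, would give hydroxytetralin A4. Its dehydration would give 12 directly.
- Merits: the most convergent construction; all carbons arrive at the right oxidation level; the C4 oxygen leaves as water, so the triflation and reduction of the chosen plan are not needed.
- Weak points: A6 is itself a chromophore that can isomerise about its double bond under the same light. The photoenol of a diarylmethane must keep its aryl group outward. The enantiocontrol of this titanium system is established for simpler ortho-methylbenzaldehydes with chelating dienophiles, and the C1 configuration set here cannot be corrected later (C2 can, by epimerisation).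
- Comparison: this road is shorter by two or three steps. The chosen plan offers ground-state ionic steps whose selectivities each rest on a ring constraint, and no competition between two light-absorbing partners.

**Alternative 3:** Ring B is cut at C1–C2 and C4–C4a. A chiral phosphoric acid would ionise diaryl carbinol A8 at C1, the C2 enol of methoxymethylene diketone A9 would add there, and TfOH would then let C4a of ring A displace methoxide at C4. The product is A7, the hexamethyl ether with the 4-hydroxyphenyl group already free.
- Merits: two simple fragments; an organocatalytic stereo-determining step; C3=C4 present from the outset; one ether fewer to cleave. On paper this is the shortest route.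
- Weak points: the nucleophilic carbon of A9 is the α-methylene of a single ketone, far less enolised than the 1,3-dicarbonyl, naphthol or indole partners for which such additions are secure. A9 is also an acid-labile vinylogous ester. Two open-chain stereocentres form at once. With a free para-hydroxyphenyl group on C1, the C1–C2 bond can re-ionise in TfOH, so enantiomeric purity is at risk during ring closure.
- Comparison: this road has the best step economy of the four. In the chosen plan C1 is made under the control of a ring-bound C2 centre and carries a methyl-capped aryl group that cannot re-ionise in this way.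

Key step: step 3

Remark: the sense of induction of a cinchona ammonium ylide on this indenone cannot be derived with confidence; of the pseudoenantiomeric quinine- and quinidine-derived ethers, the one that furnishes 8 as drawn is used.

## Route

Step 1
Reactants: 1 5,6-dimethoxy-2,3-dihydro-1H-inden-1-one; 2 methyl 2,4-dimethoxybenzoate
Product: 3 2-(2,4-dimethoxybenzoyl)-5,6-dimethoxy-2,3-dihydro-1H-inden-1-one (racemic, largely enolised)
Conditions: NaH (2.2 equiv), THF, reflux, 1 added slowly to NaH and excess 2; aq. HCl work-up
Reagents that add atoms: none
Why: Crossed Claisen condensation: the sodium enolate of 1 is acylated by the non-enolisable ester 2 and the equilibrium is pulled over by deprotonation of the β-diketone 3; slow addition of 1 keeps aldol self-condensation of the indanone down.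

Step 2
Reactants: 3 2-(2,4-dimethoxybenzoyl)-5,6-dimethoxy-2,3-dihydro-1H-inden-1-one
Product: 6 2-(2,4-dimethoxybenzoyl)-5,6-dimethoxy-1H-inden-1-one, via 2-phenylselanyl diketone 4 (not isolated), via selenoxide 5 (not isolated)
Conditions: PhSeCl, pyridine, CH2Cl2, 0 °C; then H2O2 (30% aq.), 0 °C; cold aq. NaHCO3 wash, dried solution used at once
Reagents that add atoms: none
Why: α-Selenenylation of the enolised β-diketone, oxidation to the selenoxide and syn-elimination, which can only take a benzylic hydrogen from C1 and runs at or below 0 °C; the enedione 6 is a strong Michael acceptor that can dimerise, so it is kept cold, dilute and base-free and goes straight into step 3.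

Step 3
Reactants: 6 2-(2,4-dimethoxybenzoyl)-5,6-dimethoxy-1H-inden-1-one; 7 2-bromo-1-(2,4-dimethoxyphenyl)ethan-1-one
Product: 8 (1S,1aR,6aR)-1,6a-bis(2,4-dimethoxybenzoyl)-3,4-dimethoxy-1a,6a-dihydrocyclopropa[a]inden-6(1H)-one (cis-fused; aroyl group on the apex carbon exo)
Conditions: 7 (1.2 equiv), 9-O-methylquinine or 9-O-methylquinidine (20 mol %, whichever leads to (1S,1aR,6aR)-8), Cs2CO3 (1.5 equiv), MeCN, 0 °C to rt; CH2Cl2 solution of 6 added over several hours
Reagents that add atoms: none
Why: Michael-initiated ring closure through a chiral ammonium ylide: the quinuclidine nitrogen of the catalyst is alkylated by 7, Cs2CO3 deprotonates the salt to the aroyl-stabilised ylide, and its carbon (C2) adds to C1, the β-carbon of enedione 6, giving a caesium 1,3-diketonate still bound to the catalyst. Ring closure is a 3-exo-tet displacement of the amine at C2 by the enolate carbon C3, which forms C2–C3, closes the cyclopropane and releases the catalyst. The closest known reaction type is the cinchona-amine-catalysed cyclopropanation of electron-poor alkenes with α-bromo ketones, and ylide cyclopropanation of 2-arylidene-1,3-indanediones to spirocyclopropanes shows that a diketonate of this kind can close at carbon. C1 and C3 are set together by the face of the planar indenone that the chiral ylide attacks, because a three-membered ring can only be cis-fused to the five-membered one; C2 is set in the ring closure, where reversible ylide addition lets the betaine that places the aroyl group exo, away from ring A and the C4 carbonyl, close faster. The step needs enantioface selection (catalyst), exo selectivity (substrate) and closure at carbon rather than oxygen: the ring oxygen at C4 cannot reach C2, the aroyl oxygen is turned away from C2 in the chelated caesium diketonate, and the low temperature guards against later isomerisation of 8 to a dihydrofuran. Slow addition of 6 keeps its stationary concentration, and so its dimerisation, low.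

Step 4
Reactants: 8 (1S,1aR,6aR)-1,6a-bis(2,4-dimethoxybenzoyl)-3,4-dimethoxy-1a,6a-dihydrocyclopropa[a]inden-6(1H)-one; 9 anisole
Product: 10 [(1R,2S)-4-hydroxy-6,7-dimethoxy-1-(4-methoxyphenyl)-1,2-dihydronaphthalene-2,3-diyl]bis[(2,4-dimethoxyphenyl)methanone] (enol form of the C4 ketone)
Conditions: Sc(OTf)3 (20 mol %), anisole (10 equiv), HFIP, 0 °C to rt
Reagents that add atoms: none
Why: Lewis-acid-catalysed Friedel–Crafts ring opening of a donor–acceptor cyclopropane: Sc(OTf)3 chelates the C4/C3 1,3-dicarbonyl unit and polarises C1–C3, the only bond joining the donor carbon (ring A, para-methoxy) to a carbon with two acceptors, and its cleavage turns the five-membered ring into ring B. Anisole attacks C1 through its para position anti to the departing C3 (inversion); if the opening runs through the free benzylic cation, the C2 aroyl group shields one face of the nearly flat ring, so both paths give the 1,2-trans product and the retained C2 centre fixes C1 as R, while HFIP and excess anisole favour capture over loss of the C2 proton.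

Step 5
Reactants: 10 [(1R,2S)-4-hydroxy-6,7-dimethoxy-1-(4-methoxyphenyl)-1,2-dihydronaphthalene-2,3-diyl]bis[(2,4-dimethoxyphenyl)methanone]
Product: 11 [(1R,2S)-6,7-dimethoxy-1-(4-methoxyphenyl)-4-(trifluoromethanesulfonyloxy)-1,2-dihydronaphthalene-2,3-diyl]bis[(2,4-dimethoxyphenyl)methanone]
Conditions: NaH, THF, 0 °C; PhNTf2, 0 °C to rt; aq. NH4Cl work-up
Reagents that add atoms: N-phenylbis(trifluoromethanesulfonimide), O=S(=O)(N(c1ccccc1)S(=O)(=O)C(F)(F)F)C(F)(F)F
Why: O-Sulfonylation of the sodium diketonate (enol triflate formation); as is usual for cyclic 2-acyl ketones the endocyclic enol triflate is expected, the aroyl oxygen being shielded by its twisted ortho-methoxyaryl ring and the C2 substituent; C2 may epimerise in base, but trans is the stable arrangement beside the fixed C1 aryl group.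

Step 6
Reactants: 11 [(1R,2S)-6,7-dimethoxy-1-(4-methoxyphenyl)-4-(trifluoromethanesulfonyloxy)-1,2-dihydronaphthalene-2,3-diyl]bis[(2,4-dimethoxyphenyl)methanone]
Product: 12 [(1R,2S)-6,7-dimethoxy-1-(4-methoxyphenyl)-1,2-dihydronaphthalene-2,3-diyl]bis[(2,4-dimethoxyphenyl)methanone]
Conditions: Pd(OAc)2 (5 mol %), PPh3 (10 mol %), HCO2H, Et3N, DMF, 60 °C
Reagents that add atoms: none
Why: Palladium-catalysed formate reduction of an enol triflate: zerovalent palladium formed in situ inserts into the activated C4–O bond, formate replaces triflate, and loss of CO2 then reductive elimination puts hydrogen on C4, leaving C3=C4, both ketones and the aryl ethers untouched.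

Step 7
Reactants: 12 [(1R,2S)-6,7-dimethoxy-1-(4-methoxyphenyl)-1,2-dihydronaphthalene-2,3-diyl]bis[(2,4-dimethoxyphenyl)methanone]
Product: 13 [(1R,2S)-6,7-dihydroxy-1-(4-hydroxyphenyl)-1,2-dihydronaphthalene-2,3-diyl]bis[(2,4-dihydroxyphenyl)methanone]
Conditions: BBr3 (15 equiv), CH2Cl2, −78 °C to rt; MeOH then aq. NaHCO3 under argon
Reagents that add atoms: none
Why: Lewis-acid cleavage of aryl methyl ethers: each ether oxygen binds boron and bromide removes the methyl group by SN2, the two ortho-methoxy groups being helped by chelation to their ketones; low temperature, excess reagent and a buffered oxygen-free work-up limit closure of a 2'-hydroxyl onto C4 and oxidation of the catechol, and no stereocentre is touched.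

## Compound list

1 | 5,6-dimethoxy-2,3-dihydro-1H-inden-1-one | COc1cc2CCC(=O)c2cc1OC | starting material
2 | methyl 2,4-dimethoxybenzoate | COC(=O)c1ccc(OC)cc1OC | starting material
3 | 2-(2,4-dimethoxybenzoyl)-5,6-dimethoxy-2,3-dihydro-1H-inden-1-one (racemic, enolisable) | COc1cc2CC(C(=O)c3ccc(OC)cc3OC)C(=O)c2cc1OC | intermediate
4 | 2-(2,4-dimethoxybenzoyl)-5,6-dimethoxy-2-(phenylselanyl)-2,3-dihydro-1H-inden-1-one (racemic, not isolated) | COc1cc2CC([Se]c3ccccc3)(C(=O)c3ccc(OC)cc3OC)C(=O)c2cc1OC | intermediate
5 | 2-(2,4-dimethoxybenzoyl)-5,6-dimethoxy-2-(phenylseleninyl)-2,3-dihydro-1H-inden-1-one (stereoisomer mixture, not isolated) | COc1cc2CC([Se](=O)c3ccccc3)(C(=O)c3ccc(OC)cc3OC)C(=O)c2cc1OC | intermediate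
6 | 2-(2,4-dimethoxybenzoyl)-5,6-dimethoxy-1H-inden-1-one | COc1cc2C=C(C(=O)c3ccc(OC)cc3OC)C(=O)c2cc1OC | intermediate
7 | 2-bromo-1-(2,4-dimethoxyphenyl)ethan-1-one | COc1ccc(C(=O)CBr)c(OC)c1 | starting material
8 | (1S,1aR,6aR)-1,6a-bis(2,4-dimethoxybenzoyl)-3,4-dimethoxy-1a,6a-dihydrocyclopropa[a]inden-6(1H)-one | O=C1c2cc(OC)c(OC)cc2[C@H]2[C@H](C(=O)c3ccc(OC)cc3OC)[C@@]12C(=O)c1ccc(OC)cc1OC | intermediate
9 | anisole (methoxybenzene) | COc1ccccc1 | starting material
10 | [(1R,2S)-4-hydroxy-6,7-dimethoxy-1-(4-methoxyphenyl)-1,2-dihydronaphthalene-2,3-diyl]bis[(2,4-dimethoxyphenyl)methanone] | O=C(c1ccc(OC)cc1OC)C1=C(O)c2cc(OC)c(OC)cc2[C@@H](c2ccc(OC)cc2)[C@@H]1C(=O)c1ccc(OC)cc1OC | intermediate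
11 | [(1R,2S)-6,7-dimethoxy-1-(4-methoxyphenyl)-4-(trifluoromethanesulfonyloxy)-1,2-dihydronaphthalene-2,3-diyl]bis[(2,4-dimethoxyphenyl)methanone] | O=C(c1ccc(OC)cc1OC)C1=C(OS(=O)(=O)C(F)(F)F)c2cc(OC)c(OC)cc2[C@@H](c2ccc(OC)cc2)[C@@H]1C(=O)c1ccc(OC)cc1OC | intermediate
12 | [(1R,2S)-6,7-dimethoxy-1-(4-methoxyphenyl)-1,2-dihydronaphthalene-2,3-diyl]bis[(2,4-dimethoxyphenyl)methanone] | O=C(c1ccc(OC)cc1OC)C1=Cc2cc(OC)c(OC)cc2[C@@H](c2ccc(OC)cc2)[C@@H]1C(=O)c1ccc(OC)cc1OC | intermediate
13 | [(1R,2S)-6,7-dihydroxy-1-(4-hydroxyphenyl)-1,2-dihydronaphthalene-2,3-diyl]bis[(2,4-dihydroxyphenyl)methanone] | O=C(C1=Cc2cc(O)c(O)cc2[C@@H](c2ccc(O)cc2)[C@@H]1C(=O)c1ccc(O)cc1O)c1ccc(O)cc1O | target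

## Step count and uncertain steps

Total: 7 steps. Longest linear sequence: 7 steps (1 → 3 → 6 → 8 → 10 → 11 → 12 → 13); 2, 7 and 9 enter as purchased.

**Step 3 (key step).**
- Most likely failure: O-alkylation in the ring-closing event. The diketonate could close through its aroyl oxygen, or 8 could be re-opened by the amine and re-closed at oxygen, because 1,3-diketone enolates often prefer five-ring O-closure to three-ring C-closure.
- Further risks: dimerisation of 6 before the ylide captures it, and weak facial discrimination on a small, flat acceptor.
- Fallback: sets out from 6 and reverses the polarity of the ring closure, so the diketone carbon is the electrophile and cannot close through its own oxygen. A Mukaiyama–Michael addition of the trimethylsilyl enol ether of 2',4'-dimethoxyacetophenone F1 to 6, catalysed by Cu(OTf)2 with a chiral bis(oxazoline) ligand that chelates the 2-acyl enone, would give Michael adduct F2 with C1 set. Chlorination of its diketone carbon C3 with N-chlorosuccinimide, anti to the C1 side chain, would give tertiary chloride F3. DBU would then generate the C2 ketone enolate, which displaces chloride at C3 in a 3-exo-tet closure. The route is rejoined at 8.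

**Step 4.**
- Most likely failure: loss of the C2 proton from the ring-opened benzylic cation (aromatisation of ring B, which erases both stereocentres) outrunning capture by the weakly nucleophilic anisole.
- Further risks: cleavage of the C1–C2 bond, which overlaps better with the ring A π-system than the in-plane fusion bond, and acid-promoted cyclodehydration of the 1,4-diketone.
- Fallback: sets out from 8 and replaces the cationic arylation by a homoconjugate addition. Lithium bis(4-methoxyphenyl)cuprate (from 4-bromoanisole, tBuLi and CuI) in THF/Et2O at −78 to −20 °C would open the doubly activated cyclopropane at C1 with inversion, without a free cation. Protonation of the diketonate rejoins the route at 10. No new compound is involved.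

**Step 5.**
- Most likely failure: sulfonylation at the aroyl oxygen instead of the ring oxygen, since the diketonate is ambident. After reduction this would leave the C4 carbonyl in place.
- Fallback: sets out from 10 and moves the regiochemical decision from oxygen to carbon. Oxalyl chloride with catalytic DMF in CH2Cl2 would convert the enol through its rapidly interconverting chlorooxalates into 4-chloro enone F4, chloride adding to the more accessible β-carbon C4. A zinc–silver couple in MeOH would then replace chlorine by hydrogen. The route is rejoined at 12.

**Step 7.**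
- Most likely failure: incomplete cleavage of the two methoxy groups para to the boron-complexed ketones, combined with loss of the heptaphenol during isolation (oxa-Michael closure onto C4, air oxidation of the catechol on silica).
- Fallback: sets out from 12 and separates cleavage from isolation. After BBr3 treatment the crude phenol mixture would be peracetylated (Ac2O, pyridine, DMAP) to heptaacetate F5, which can be chromatographed and freed of under-cleaved material. The acetates would then be removed under near-neutral conditions (NH4OAc, aq. MeOH, rt, degassed). The route is rejoined at 13.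

## Further compounds

F1 | step 3 | 1-(2,4-dimethoxyphenyl)-1-(trimethylsilyloxy)ethene | C=C(O[Si](C)(C)C)c1ccc(OC)cc1OC
F2 | step 3 | (3S)-2-(2,4-dimethoxybenzoyl)-3-[2-(2,4-dimethoxyphenyl)-2-oxoethyl]-5,6-dimethoxy-2,3-dihydro-1H-inden-1-one (C2 epimers and enol) | COc1cc2[C@@H](CC(=O)c3ccc(OC)cc3OC)C(C(=O)c3ccc(OC)cc3OC)C(=O)c2cc1OC
F3 | step 3 | (2S,3R)-2-chloro-2-(2,4-dimethoxybenzoyl)-3-[2-(2,4-dimethoxyphenyl)-2-oxoethyl]-5,6-dimethoxy-2,3-dihydro-1H-inden-1-one | COc1cc2[C@@H](CC(=O)c3ccc(OC)cc3OC)[C@@](Cl)(C(=O)c3ccc(OC)cc3OC)C(=O)c2cc1OC
F0 | step 4 | none | none
F4 | step 5 | [(1R,2S)-4-chloro-6,7-dimethoxy-1-(4-methoxyphenyl)-1,2-dihydronaphthalene-2,3-diyl]bis[(2,4-dimethoxyphenyl)methanone] | O=C(c1ccc(OC)cc1OC)C1=C(Cl)c2cc(OC)c(OC)cc2[C@@H](c2ccc(OC)cc2)[C@@H]1C(=O)c1ccc(OC)cc1OC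
F5 | step 7 | [(1R,2S)-6,7-diacetoxy-1-(4-acetoxyphenyl)-1,2-dihydronaphthalene-2,3-diyl]bis[(2,4-diacetoxyphenyl)methanone] | O=C(C1=Cc2cc(OC(C)=O)c(OC(C)=O)cc2[C@@H](c2ccc(OC(C)=O)cc2)[C@@H]1C(=O)c1ccc(OC(C)=O)cc1OC(C)=O)c1ccc(OC(C)=O)cc1OC(C)=O
A1 | alternative 1 | (1R,2S)-6,7-bis(pinacolatoboryl) analogue of the target, pentamethyl ether | O=C(c1ccc(OC)cc1OC)C1=Cc2cc(B3OC(C)(C)C(C)(C)O3)c(B3OC(C)(C)C(C)(C)O3)cc2[C@@H](c2ccc(OC)cc2)[C@@H]1C(=O)c1ccc(OC)cc1OC
A2 | alternative 1 | 1,7-diyne with C1 and C2 configured as in the target and the C4 alkyne cis to C2 | C#C[C@@H](c1ccc(OC)cc1)[C@H](C(=O)c1ccc(OC)cc1OC)/C(C(=O)c1ccc(OC)cc1OC)=C\C#C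
A3 | alternative 1 | 1,2-bis(4,4,5,5-tetramethyl-1,3,2-dioxaborolan-2-yl)ethyne | CC1(C)OB(C#CB2OC(C)(C)C(C)(C)O2)OC1(C)C
A4 | alternative 2 | 4-hydroxytetralin cycloadduct, heptamethyl ether (C1 aryl and C4 hydroxyl cis, C2 and C3 aroyl groups trans) | O=C(c1ccc(OC)cc1OC)[C@H]1[C@@H](O)c2cc(OC)c(OC)cc2[C@@H](c2ccc(OC)cc2)[C@@H]1C(=O)c1ccc(OC)cc1OC
A5 | alternative 2 | 4,5-dimethoxy-2-(4-methoxybenzyl)benzaldehyde | COc1ccc(Cc2cc(OC)c(OC)cc2C=O)cc1
A6 | alternative 2 | (E)-1,4-bis(2,4-dimethoxyphenyl)but-2-ene-1,4-dione | COc1ccc(C(=O)/C=C/C(=O)c2ccc(OC)cc2OC)c(OC)c1
A7 | alternative 3 | (1R,2S)-hexamethyl ether of the target with the 4-hydroxyphenyl group free | O=C(c1ccc(OC)cc1OC)C1=Cc2cc(OC)c(OC)cc2[C@@H](c2ccc(O)cc2)[C@@H]1C(=O)c1ccc(OC)cc1OC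
A8 | alternative 3 | (3,4-dimethoxyphenyl)(4-hydroxyphenyl)methanol (racemic) | COc1ccc(C(O)c2ccc(O)cc2)cc1OC
A9 | alternative 3 | 2-(methoxymethylidene)-1,4-bis(2,4-dimethoxyphenyl)butane-1,4-dione (E/Z mixture) | COC=C(CC(=O)c1ccc(OC)cc1OC)C(=O)c1ccc(OC)cc1OC
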